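**Retrosynthetic overview**
- Target 20 is a (2S)-flavanone; the last two steps unmask the C4 ketone from a spiro-1,3-dithiane and cleave two MOM ethers (20 ⇐ 19 ⇐ 18).
- Key disconnection (18 ⇒ 11 + 14): ring C is opened at the aryl ether bond O1–C8a and the C8–CH2 bond of the side chain is cut in the same operation, both on a C8–C8a aryne of ring A. The enabling feature is that on ring A the ether oxygen (at C8a) and the five-carbon side chain (at C8) are ortho neighbours beside the C7 oxygen, while the C2 oxygen is tied through C3–C4 to C4a and can therefore reach only C8a.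
- Aryne precursor 11 carries fluorine at C8a, hydrogen at C8 (between F and OMOM), C4 as a 1,3-dithiane and the (S)-carbinol at C2 (CBS reduction). 11 ⇐ ynone 9 + propane-1,3-dithiol; 9 ⇐ alkyne 6 (ring A) + aldehyde 3 (ring B, both prenyl groups by Stille coupling).
- The side-chain stereocentre comes from (S)-2-(prop-1-en-2-yl)oxirane 14 (methacrolein, Corey–Chaykovsky, hydrolytic kinetic resolution).
- Ring order: rings A and B are purchased benzenes; temporary dithiane ring (step 7); ring C (step 11); dithiane ring removed (step 12).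

Key step: step 11

Assumption: flavanone numbering (O1, C2, C3, C4, C4a, C5–C8, C8a) is used for all intermediates, also before ring C exists; tributyl(3-methylbut-2-en-1-yl)stannane, the Ohira–Bestmann reagent, (R)-2-methyl-CBS-oxazaborolidine and (S,S)-(salen)Co(OAc) are taken as purchased.

**Route**

Step 1
Reactants: 1 4-hydroxy-3,5-diiodobenzaldehyde
Product: 2 3,5-diiodo-4-(methoxymethoxy)benzaldehyde
Conditions: MOMCl, iPr2NEt, DMF, 0 °C to rt
Reagents that add atoms: chloromethyl methyl ether (MOMCl), COCCl
Why: O-alkylation of the acidic phenol (Williamson-type) should give a MOM ether that tolerates organolithium reagents and is cleaved by acid at the end.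

Step 2
Reactants: 2 3,5-diiodo-4-(methoxymethoxy)benzaldehyde
Product: 3 4-(methoxymethoxy)-3,5-bis(3-methylbut-2-en-1-yl)benzaldehyde
Conditions: tributyl(3-methylbut-2-en-1-yl)stannane (2.5 equiv), Pd(PPh3)4 (10 mol%), DMF, 90 °C
Reagents that add atoms: tributyl(3-methylbut-2-en-1-yl)stannane, CCCC[Sn](CCCC)(CCCC)CC=C(C)C
Why: A twofold Stille coupling of the aryl iodides should give the linear prenyl groups by reductive elimination at the less substituted allyl terminus, and the aldehyde is tolerated.

Step 3
Reactants: 4 2-fluoro-4-hydroxybenzaldehyde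
Product: 5 2-fluoro-4-(methoxymethoxy)benzaldehyde
Conditions: MOMCl, iPr2NEt, CH2Cl2, 0 °C to rt
Reagents that add atoms: chloromethyl methyl ether (MOMCl), COCCl
Why: O-alkylation of the phenol (Williamson-type) installs the group that later directs lithiation to C8 and stabilises the C8 carbanion.

Step 4
Reactants: 5 2-fluoro-4-(methoxymethoxy)benzaldehyde
Product: 6 1-ethynyl-2-fluoro-4-(methoxymethoxy)benzene
Conditions: dimethyl (1-diazo-2-oxopropyl)phosphonate, K2CO3, MeOH, rt
Reagents that add atoms: dimethyl (1-diazo-2-oxopropyl)phosphonate (Ohira–Bestmann reagent), CC(=O)C(=[N+]=[N-])P(=O)(OC)OC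
Why: Seyferth–Gilbert homologation in the Ohira–Bestmann form should convert the aryl aldehyde into the terminal alkyne under mild base that leaves the aryl fluoride and the MOM ether untouched.

Step 5
Reactants: 6 1-ethynyl-2-fluoro-4-(methoxymethoxy)benzene; 3 4-(methoxymethoxy)-3,5-bis(3-methylbut-2-en-1-yl)benzaldehyde
Product: 8 3-[2-fluoro-4-(methoxymethoxy)phenyl]-1-[4-(methoxymethoxy)-3,5-bis(3-methylbut-2-en-1-yl)phenyl]prop-2-yn-1-ol (racemic), via lithium acetylide 7 (not isolated)
Conditions: n-BuLi (1.0 equiv), THF, −78 °C; then 3, −78 to 0 °C; H2O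
Reagents that add atoms: none
Why: Addition of a lithium acetylide to an aldehyde; the alkyne C–H is by far the most acidic site, so one equivalent of base should leave the fluoroarene unmetalated, and the racemic carbinol is oxidised in the next step.

Step 6
Reactants: 8 racemic propargylic alcohol
Product: 9 3-[2-fluoro-4-(methoxymethoxy)phenyl]-1-[4-(methoxymethoxy)-3,5-bis(3-methylbut-2-en-1-yl)phenyl]prop-2-yn-1-one
Conditions: activated MnO2 (excess), CH2Cl2, rt
Reagents that add atoms: none
Why: MnO2 oxidation of a benzylic and propargylic alcohol should give the ynone without touching the prenyl groups.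

Step 7
Reactants: 9 ynone
Product: 10 2-{2-[2-fluoro-4-(methoxymethoxy)phenyl]-1,3-dithian-2-yl}-1-[4-(methoxymethoxy)-3,5-bis(3-methylbut-2-en-1-yl)phenyl]ethan-1-one
Conditions: propane-1,3-dithiol (1.2 equiv), NaOMe (0.3 equiv), MeOH/CH2Cl2, −10 °C to rt
Reagents that add atoms: propane-1,3-dithiol, SCCCS
Why: A double thia-Michael addition of the dithiol to the ynone should place both sulfur atoms on the β-carbon that carries ring A (the second addition being a 6-exo-trig closure), which masks C4 at the ketone oxidation level and leaves the C2 ketone free.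

Step 8
Reactants: 10 β-keto dithiane
Product: 11 (1S)-2-{2-[2-fluoro-4-(methoxymethoxy)phenyl]-1,3-dithian-2-yl}-1-[4-(methoxymethoxy)-3,5-bis(3-methylbut-2-en-1-yl)phenyl]ethan-1-ol
Conditions: (R)-2-methyl-CBS-oxazaborolidine (20 mol%), BH3·SMe2, THF, −20 °C; MeOH
Reagents that add atoms: none
Why: CBS reduction, in which the catalyst–borane complex binds the aryl ketone with the aryl group as the large flank and CH2 as the small one, so the (R)-catalyst should deliver hydride to the Re face and set the (S)-carbinol (the later C2), as it does for acetophenone.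

Step 9
Reactants: 12 methacrolein (2-methylprop-2-enal)
Product: 13 2-(prop-1-en-2-yl)oxirane (racemic)
Conditions: trimethylsulfonium iodide, NaH, DMSO/THF, 0 °C to rt; distilled from the mixture
Reagents that add atoms: trimethylsulfonium iodide, C[S+](C)C.[I-]
Why: Corey–Chaykovsky epoxidation, in which dimethylsulfonium methylide adds 1,2 to the enal carbonyl and the betaine closes to the vinyl oxirane.

Step 10
Reactants: 13 racemic 2-(prop-1-en-2-yl)oxirane
Product: 14 (2S)-2-(prop-1-en-2-yl)oxirane
Conditions: (S,S)-(salen)Co(OAc) [acetate of trivalent cobalt with (S,S)-N,N'-bis(3,5-di-tert-butylsalicylidene)cyclohexane-1,2-diamine] (0.5 mol%), H2O (0.55 equiv), neat, 0 °C to rt; distillation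
Reagents that add atoms: none
Why: Jacobsen hydrolytic kinetic resolution of a monosubstituted terminal epoxide, in which the (S,S)-catalyst should hydrate the (R)-epoxide and leave the (S)-epoxide, by analogy with propylene oxide and other epoxides whose substituent ranks below the ring CH2O.

Step 11
Reactants: 11 (1S)-carbinol with fluoroarene and dithiane; 14 (2S)-2-(prop-1-en-2-yl)oxirane
Product: 18 (2S)-8-[(2R)-2-hydroxy-3-methylbut-3-en-1-yl]-7-(methoxymethoxy)-2-[4-(methoxymethoxy)-3,5-bis(3-methylbut-2-en-1-yl)phenyl]-2,3-dihydrospiro[chromene-4,2'-[1,3]dithiane], via dilithio species 15 (not isolated), via aryne alkoxide 16 (not isolated), via 8-lithiochroman 17 (not isolated)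
Conditions: n-BuLi (2.1 equiv), THF (0.02 M), −78 °C, 1 h; −78 to −20 °C, 1 h; recool to −78 °C, 14 (2 equiv), then BF3·OEt2 (2 equiv), 1 h; H2O
Reagents that add atoms: none
Why: Proposed new method: the first equivalent of n-BuLi gives the lithium alkoxide and the second removes H-8, the only ring hydrogen flanked by both fluorine and the MOM ether (15), and on warming LiF is lost to give the C8–C8a aryne 16, whose tethered alkoxide adds to C8a and closes ring C in a 6-exo-dig mode to leave aryllithium 17; the closest known reaction types are the generation of 3-alkoxyarynes from 2-lithio-3-fluoroaryl ethers, the intramolecular capture of arynes by tethered heteroatom nucleophiles and the BF3-promoted opening of terminal epoxides by aryllithiums, and their union in one flask with an alkoxide donor and an epoxide acceptor is the new element. The step needs oxygen at C8a and carbon at C8: the C3–C4–C4a tether lets the oxygen reach only C8a, and the C7 oxygen polarises the aryne in the same sense because it leaves the carbanion at C8 beside an inductively withdrawing oxygen. Aryllithium 17 sits between two ether oxygens, so it is stabilised by chelation and should survive until 14 and BF3·OEt2 are added at −78 °C, where this hindered, hard nucleophile should open the epoxide by SN2 attack at the unsubstituted CH2 and not at the allylic carbon or at the alkene terminus, the latter being the habit of organocopper reagents, which are therefore avoided. No stereocentre is formed: C2 keeps its S configuration because only its O–H bond reacts, and the side-chain carbinol carbon comes from 14 with its C–O bond intact, so (S)-14 gives the (R)-carbinol (the descriptor changes only because the CIP ranks of the two carbon neighbours change). The dithiane is what makes the event possible at C4: it has no carbonyl and no acidic hydrogen, and its sulfur atoms cannot add to the aryne because that would need a four-membered ring.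

Step 12
Reactants: 18 spiro-dithiane chroman
Product: 19 (2S)-8-[(2R)-2-hydroxy-3-methylbut-3-en-1-yl]-7-(methoxymethoxy)-2-[4-(methoxymethoxy)-3,5-bis(3-methylbut-2-en-1-yl)phenyl]-2,3-dihydro-4H-chromen-4-one
Conditions: MeI (excess), CaCO3, MeCN/H2O 9:1, 40 °C
Reagents that add atoms: water, O
Why: Alkylative dithiane hydrolysis, in which S-methylation makes sulfur a leaving group, the thionium ion (stabilised by the C7 and ring oxygens) is captured by water, and the buffered neutral medium should leave C2, the alkenes and the secondary alcohol untouched.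

Step 13
Reactants: 19 bis-MOM flavanone
Product: 20 (2S)-7-hydroxy-2-[4-hydroxy-3,5-bis(3-methylbut-2-en-1-yl)phenyl]-8-[(2R)-2-hydroxy-3-methylbut-3-en-1-yl]-2,3-dihydro-4H-chromen-4-one (target)
Conditions: HCl (3 M aq), MeOH, 40 °C, stopped at full conversion
Reagents that add atoms: none
Why: Acid-catalysed acetal exchange with methanol should cleave both aryl MOM ethers under conditions in which a flavanone is configurationally stable, the mild temperature being chosen to spare the prenyl groups and the allylic alcohol.

**Compound list**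

1 | 4-hydroxy-3,5-diiodobenzaldehyde | O=Cc1cc(I)c(O)c(I)c1 | starting material
2 | 3,5-diiodo-4-(methoxymethoxy)benzaldehyde | O=Cc1cc(I)c(OCOC)c(I)c1 | intermediate
3 | 4-(methoxymethoxy)-3,5-bis(3-methylbut-2-en-1-yl)benzaldehyde | O=Cc1cc(CC=C(C)C)c(OCOC)c(CC=C(C)C)c1 | intermediate
4 | 2-fluoro-4-hydroxybenzaldehyde | O=Cc1ccc(O)cc1F | starting material
5 | 2-fluoro-4-(methoxymethoxy)benzaldehyde | O=Cc1ccc(OCOC)cc1F | intermediate
6 | 1-ethynyl-2-fluoro-4-(methoxymethoxy)benzene | C#Cc1ccc(OCOC)cc1F | intermediate
7 | lithium acetylide of 6 | [Li]C#Cc1ccc(OCOC)cc1F | intermediate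
8 | 3-[2-fluoro-4-(methoxymethoxy)phenyl]-1-[4-(methoxymethoxy)-3,5-bis(3-methylbut-2-en-1-yl)phenyl]prop-2-yn-1-ol (racemic) | OC(C#Cc1ccc(OCOC)cc1F)c1cc(CC=C(C)C)c(OCOC)c(CC=C(C)C)c1 | intermediate
9 | 3-[2-fluoro-4-(methoxymethoxy)phenyl]-1-[4-(methoxymethoxy)-3,5-bis(3-methylbut-2-en-1-yl)phenyl]prop-2-yn-1-one | O=C(C#Cc1ccc(OCOC)cc1F)c1cc(CC=C(C)C)c(OCOC)c(CC=C(C)C)c1 | intermediate
10 | 2-{2-[2-fluoro-4-(methoxymethoxy)phenyl]-1,3-dithian-2-yl}-1-[4-(methoxymethoxy)-3,5-bis(3-methylbut-2-en-1-yl)phenyl]ethan-1-one | O=C(CC1(c2ccc(OCOC)cc2F)SCCCS1)c1cc(CC=C(C)C)c(OCOC)c(CC=C(C)C)c1 | intermediate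
11 | (1S)-2-{2-[2-fluoro-4-(methoxymethoxy)phenyl]-1,3-dithian-2-yl}-1-[4-(methoxymethoxy)-3,5-bis(3-methylbut-2-en-1-yl)phenyl]ethan-1-ol | O[C@H](c1cc(CC=C(C)C)c(OCOC)c(CC=C(C)C)c1)CC1(c2ccc(OCOC)cc2F)SCCCS1 | intermediate
12 | methacrolein (2-methylprop-2-enal) | C=C(C)C=O | starting material
13 | 2-(prop-1-en-2-yl)oxirane (racemic) | C=C(C)C1CO1 | intermediate
14 | (2S)-2-(prop-1-en-2-yl)oxirane | C=C(C)[C@H]1CO1 | intermediate
15 | lithium alkoxide of 11 lithiated at C8 (the ring carbon between C–F and C–OMOM) | [Li]O[C@H](c1cc(CC=C(C)C)c(OCOC)c(CC=C(C)C)c1)CC1(c2ccc(OCOC)c([Li])c2F)SCCCS1 | intermediate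
16 | lithium alkoxide of the C8–C8a aryne formed from 15 by loss of LiF | [Li]O[C@H](c1cc(CC=C(C)C)c(OCOC)c(CC=C(C)C)c1)CC1(C2=CC=C(OCOC)C#C2)SCCCS1 | intermediate
17 | (2S)-8-lithio-7-(methoxymethoxy)-2-[4-(methoxymethoxy)-3,5-bis(3-methylbut-2-en-1-yl)phenyl]-2,3-dihydrospiro[chromene-4,2'-[1,3]dithiane] | [Li]c1c(OCOC)ccc2c1O[C@H](c1cc(CC=C(C)C)c(OCOC)c(CC=C(C)C)c1)CC21SCCCS1 | intermediate
18 | (2S)-8-[(2R)-2-hydroxy-3-methylbut-3-en-1-yl]-7-(methoxymethoxy)-2-[4-(methoxymethoxy)-3,5-bis(3-methylbut-2-en-1-yl)phenyl]-2,3-dihydrospiro[chromene-4,2'-[1,3]dithiane] | C=C(C)[C@H](O)Cc1c(OCOC)ccc2c1O[C@H](c1cc(CC=C(C)C)c(OCOC)c(CC=C(C)C)c1)CC21SCCCS1 | intermediate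
19 | (2S)-8-[(2R)-2-hydroxy-3-methylbut-3-en-1-yl]-7-(methoxymethoxy)-2-[4-(methoxymethoxy)-3,5-bis(3-methylbut-2-en-1-yl)phenyl]-2,3-dihydro-4H-chromen-4-one | C=C(C)[C@H](O)Cc1c(OCOC)ccc2c1O[C@H](c1cc(CC=C(C)C)c(OCOC)c(CC=C(C)C)c1)CC2=O | intermediate
20 | (2S)-7-hydroxy-2-[4-hydroxy-3,5-bis(3-methylbut-2-en-1-yl)phenyl]-8-[(2R)-2-hydroxy-3-methylbut-3-en-1-yl]-2,3-dihydro-4H-chromen-4-one | C=C(C)[C@H](O)Cc1c(O)ccc2c1O[C@H](c1cc(CC=C(C)C)c(O)c(CC=C(C)C)c1)CC2=O | target

**Step count**

Total: 13 steps. Longest linear sequence: 9 steps (steps 3, 4, 5, 6, 7, 8, 11, 12 and 13, from 4).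

**Steps most likely to fail**

1. Step 11 (carries the label). What may go wrong: the aryne may be intercepted intermolecularly (by butyllithium or by a second aryllithium) before the alkoxide closes ring C; the aryllithium may be protonated before capture; or the vinyl epoxide may be opened at the allylic carbon or with allylic transposition. Fallback with known chemistry, from 11 back to 18: ring C is closed first by intramolecular nucleophilic aromatic substitution of the fluoride by the potassium alkoxide (KOt-Bu, DMF, 80 °C, a known way from 3-(2-fluorophenyl)propanols to chromans). This should give (2S)-7-(methoxymethoxy)-2-[4-(methoxymethoxy)-3,5-bis(3-methylbut-2-en-1-yl)phenyl]-2,3-dihydrospiro[chromene-4,2'-[1,3]dithiane] F1. Its C8, now flanked by the ring oxygen and the MOM ether, is lithiated by directed ortho-metalation (n-BuLi, THF, 0 °C). The aryllithium is then treated with 14 and BF3·OEt2 at −78 °C, which returns to the route at 18.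

2. Step 13. What may go wrong: acid may open and reclose the chromanone ring with loss of configuration at C2, or may drive cyclisation of a prenyl group or of the allylic alcohol side chain onto a freed phenol. Fallback, from 18 to 20: the order of the two unmasking operations is exchanged. Compound 18 is treated with HCl in MeOH first, while C4 is still a dithiane and no chromanone is present that could open to a chalcone. This should give (2S)-8-[(2R)-2-hydroxy-3-methylbut-3-en-1-yl]-2-[4-hydroxy-3,5-bis(3-methylbut-2-en-1-yl)phenyl]-2,3-dihydrospiro[chromene-4,2'-[1,3]dithian]-7-ol F2. Its dithiane is then hydrolysed under the buffered MeI/CaCO3 conditions of step 12, which gives 20 directly, so the ketone never meets acid.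

3. Step 2. What may go wrong: allyl transposition during transmetalation or reductive elimination may deliver 1,1-dimethylallyl groups, and the second, more hindered coupling may stall. Fallback, from 2 back to 3: a twofold Stille coupling with allyltributylstannane (Pd(PPh3)4, DMF, 90 °C), for which transposition is degenerate, should give 4-(methoxymethoxy)-3,5-di(prop-2-en-1-yl)benzaldehyde F3. Cross-metathesis with 2-methylbut-2-ene (second-generation Grubbs catalyst, CH2Cl2, 40 °C) then turns both allyl groups into prenyl groups and returns to the route at 3.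

**Further compounds**

F1 | step 11 | (2S)-7-(methoxymethoxy)-2-[4-(methoxymethoxy)-3,5-bis(3-methylbut-2-en-1-yl)phenyl]-2,3-dihydrospiro[chromene-4,2'-[1,3]dithiane] | COCOc1ccc2c(c1)O[C@H](c1cc(CC=C(C)C)c(OCOC)c(CC=C(C)C)c1)CC21SCCCS1
F2 | step 13 | (2S)-8-[(2R)-2-hydroxy-3-methylbut-3-en-1-yl]-2-[4-hydroxy-3,5-bis(3-methylbut-2-en-1-yl)phenyl]-2,3-dihydrospiro[chromene-4,2'-[1,3]dithian]-7-ol | C=C(C)[C@H](O)Cc1c(O)ccc2c1O[C@H](c1cc(CC=C(C)C)c(O)c(CC=C(C)C)c1)CC21SCCCS1
F3 | step 2 | 4-(methoxymethoxy)-3,5-di(prop-2-en-1-yl)benzaldehyde | O=Cc1cc(CC=C)c(OCOC)c(CC=C)c1
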